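The route rests on cutting the side chain between the acetoxy-bearing carbon C2' and the neighbouring methylene C3' of the undecyl tail. C2' is flanked by two CH2 groups that a ketone reduction could hardly tell apart. Its own acetoxy oxygen, however, makes a C2'–Br bond radical-labile and gives nickel a handle. A stereoconvergent nickel-hydride coupling therefore joins a racemic 1-bromoalkyl acetate (made in the flask from an arylacetaldehyde and acetyl bromide) with 1-undecene and a silane. One operation forms C2'–C3', sets the R centre and installs the native acetate. The quinone ring is carried as an O-benzyl guaiacol ring from o-eugenol and unveiled at the end by hydrogenolysis and para-oxidation.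

Key step: step 3

Assumption: the sense of induction in step 3 is set by the ligand alone and both antipodes of the C2-symmetric isopropylidene-bridged bis(oxazoline) L* are available, so L* denotes the antipode that delivers the R acetate.

Step 1
Reactants: 1 o-eugenol (2-allyl-6-methoxyphenol)
Product: 2 1-allyl-2-(benzyloxy)-3-methoxybenzene
Conditions: BnBr, K2CO3, DMF, rt
Reagents that add atoms: benzyl bromide, BrCc1ccccc1
Why: Williamson ether synthesis: the phenoxide formed by K2CO3 displaces bromide from benzyl bromide in an SN2 reaction, and the benzyl ether masks the acidic, oxidisable phenol until after the coupling.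

Step 2
Reactants: 2 1-allyl-2-(benzyloxy)-3-methoxybenzene
Product: 4 2-[2-(benzyloxy)-3-methoxyphenyl]acetaldehyde, via secondary ozonide 3 (not isolated)
Conditions: O3, CH2Cl2, −78 °C (Sudan Red 7B end-point); then Me2S, −78 °C to rt; used promptly
Reagents that add atoms: ozone, [O-][O+]=O
Why: Ozonolysis by the Criegee mechanism: the isolated terminal alkene is by far the most reactive π bond towards ozone at −78 °C, and reduction of ozonide 3 with Me2S releases the arylacetaldehyde without over-oxidation.

Step 3
Reactants: 4 2-[2-(benzyloxy)-3-methoxyphenyl]acetaldehyde; 5 1-undecene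
Product: 7 (R)-1-[2-(benzyloxy)-3-methoxyphenyl]tridecan-2-yl acetate, via racemic bromo acetate 6 (not isolated)
Conditions: AcBr, CH2Cl2, 0 °C to rt, solvent swap; then 5, NiBr2·diglyme (cat.), bis(oxazoline) L* (cat.), (EtO)3SiH, K3PO4·H2O, iPr2O, rt
Reagents that add atoms: acetyl bromide, CC(=O)Br
Why: Acetyl bromide first adds across the C=O of 4 to give the racemic 1-bromoalkyl acetate 6; a ligated nickel hydride (from NiBr2, silane and phosphate) then inserts 1-undecene in the anti-Markovnikov sense to a primary undecylnickel species, nickel abstracts bromine from either enantiomer of 6 to give one planar α-acetoxyalkyl radical, and capture of this radical by the chiral alkylnickel followed by reductive elimination forms the C2'–C3' bond. The closest known reaction type is the nickel-hydride-catalysed enantioconvergent alkyl–alkyl coupling of racemic 1-haloalkyl esters with terminal olefins and a hydrosilane, including its four-component form that starts from aldehyde and acyl bromide. No ring is closed. The only new stereocentre, C2', is set by the chiral bis(oxazoline) on nickel in the radical-capture and reductive-elimination stage, helped by coordination of the acetate carbonyl oxygen, so both enantiomers of 6 should converge on the R acetate. The step needs linear regioselectivity in the hydrometallation (secured by the unbiased terminal olefin), coupling faster than hydrodebromination or loss of HBr towards the styryl acetate (secured by the mild, heterogeneous phosphate base at room temperature) and an inert arene, which is why the ring is carried as benzyl and methyl ethers and not as the nickel- and silane-sensitive quinone.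

Step 4
Reactants: 7 (R)-1-[2-(benzyloxy)-3-methoxyphenyl]tridecan-2-yl acetate
Product: 8 (R)-1-(2-hydroxy-3-methoxyphenyl)tridecan-2-yl acetate
Conditions: H2 (1 atm), Pd/C, EtOAc, rt
Reagents that add atoms: none
Why: Catalytic hydrogenolysis of a benzyl aryl ether: only the O–CH2Ph bond is benzylic, whereas the C2' acetate is homobenzylic and therefore stays in place with its configuration untouched.

Step 5
Reactants: 8 (R)-1-(2-hydroxy-3-methoxyphenyl)tridecan-2-yl acetate
Product: 9 (R)-1-(5-methoxy-3,6-dioxocyclohexa-1,4-dien-1-yl)tridecan-2-yl acetate, that is 2-[(2R)-2-acetoxytridecyl]-6-methoxy-1,4-benzoquinone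
Conditions: (KSO3)2NO (Fremy's salt, 2.5 equiv), KH2PO4 buffer, acetone/H2O, rt
Reagents that add atoms: potassium nitrosodisulfonate (KSO3)2NO, [K+].[K+].[O]N(S(=O)(=O)[O-])S(=O)(=O)[O-]
Why: Teuber oxidation: one equivalent of the nitroxyl radical takes the phenolic hydrogen, a second adds to the free para carbon of the 2,6-disubstituted phenoxyl radical and collapses to the para-quinone, and the near-neutral buffer leaves the acetate and C2' unchanged.

Compound list
1 | o-eugenol (2-allyl-6-methoxyphenol) | C=CCc1cccc(OC)c1O | starting material
2 | 1-allyl-2-(benzyloxy)-3-methoxybenzene | C=CCc1cccc(OC)c1OCc1ccccc1 | intermediate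
3 | 3-{[2-(benzyloxy)-3-methoxyphenyl]methyl}-1,2,4-trioxolane (secondary ozonide, racemic) | C1OC(Cc2cccc(OC)c2OCc2ccccc2)OO1 | intermediate
4 | 2-[2-(benzyloxy)-3-methoxyphenyl]acetaldehyde | O=CCc1cccc(OC)c1OCc1ccccc1 | intermediate
5 | 1-undecene | C=CCCCCCCCCC | starting material
6 | 2-[2-(benzyloxy)-3-methoxyphenyl]-1-bromoethyl acetate (racemic) | CC(=O)OC(Br)Cc1cccc(OC)c1OCc1ccccc1 | intermediate
7 | (R)-1-[2-(benzyloxy)-3-methoxyphenyl]tridecan-2-yl acetate | CCCCCCCCCCC[C@H](Cc1cccc(OC)c1OCc1ccccc1)OC(C)=O | intermediate
8 | (R)-1-(2-hydroxy-3-methoxyphenyl)tridecan-2-yl acetate | CCCCCCCCCCC[C@H](Cc1cccc(OC)c1O)OC(C)=O | intermediate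
9 | (R)-1-(5-methoxy-3,6-dioxocyclohexa-1,4-dien-1-yl)tridecan-2-yl acetate | CCCCCCCCCCC[C@H](CC1=CC(=O)C=C(OC)C1=O)OC(C)=O | target

Total step count: 5. Longest linear sequence: 5 steps (1 to 9).

Steps most likely to fail

Step 3.
- What may go wrong:
  - Enantioselection may be weak because the small acetyl group gives the catalyst little to grip.
  - The bromo acetate may lose HBr, or its radical may take a hydrogen from the benzylic OCH2, before it couples.
- Fallback: this forms the same C2'–C3' bond by a polar, catalyst-controlled carbonyl addition and sets out from 4.
  - Commercial 1-iodoundecane (CCCCCCCCCCCI) would undergo iodine–zinc exchange (Et2Zn, CuI cat., neat, 50 °C, volatiles removed) to give diundecylzinc F1.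
  - This reagent would be added to 4 with Ti(OiPr)4 and a catalytic amount of the suitable antipode of trans-1,2-bis(trifluoromethanesulfonamido)cyclohexane (toluene, −20 °C, aqueous HCl work-up).
  - The product would be (R)-1-[2-(benzyloxy)-3-methoxyphenyl]tridecan-2-ol F2.
  - Acetylation (Ac2O, pyridine, DMAP, CH2Cl2) comes back to the route at 7.

Step 2.
- What may go wrong:
  - Ozone may attack the electron-rich ring or the benzylic ether.
  - The enolisable arylacetaldehyde may self-condense during the slow reductive work-up.
- Fallback: this sets out from 2.
  - Upjohn dihydroxylation (OsO4 cat., NMO, acetone/H2O) would give the stable, storable 3-[2-(benzyloxy)-3-methoxyphenyl]propane-1,2-diol F3.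
  - Malaprade cleavage with NaIO4 on silica gel in CH2Cl2, run just before the coupling and followed only by filtration, comes back to the route at 4.

Step 5.
- What may go wrong: the lipophilic phenol may react slowly and heterogeneously in the aqueous medium, which gives phenoxyl radicals time to dimerise or to be oxidised at the methoxy-bearing ortho position.
- Fallback: this sets out from 8 and replaces the stoichiometric nitroxyl radical in water by a catalytic aerobic oxidation in a homogeneous organic phase.
  - With Co(salen) (cat.), O2 (1 atm), DMF, rt, a cobalt-bound superoxide delivers dioxygen to the para carbon of the 2,6-disubstituted phenol.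
  - It comes back to the route at 9 and makes no compound outside the list (entry F0).

Further compounds
F1 | step 3 | diundecylzinc | CCCCCCCCCCC[Zn]CCCCCCCCCCC
F2 | step 3 | (R)-1-[2-(benzyloxy)-3-methoxyphenyl]tridecan-2-ol | CCCCCCCCCCC[C@H](Cc1cccc(OC)c1OCc1ccccc1)O
F3 | step 2 | 3-[2-(benzyloxy)-3-methoxyphenyl]propane-1,2-diol (racemic) | OCC(O)Cc1cccc(OC)c1OCc1ccccc1
F0 | step 5 | none | none
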